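Ring C is disconnected across O1–C8a and C2–C3, which reduces the flavanonol to the B-ring aldehyde (C2=O1) and a 2-fluoroaryl ketone. The C4 carbonyl of that ketone serves twice: it acidifies C3–H and, being ortho to C8a on ring A, activates the C8a–F bond for substitution. In the key step the chiral ammonium enolate of ketone 23 adds to aldehyde 24 and the resulting C2 alkoxide closes the pyranone by displacing fluoride, creating C2 and C3 (trans) in one operation. Precursor 23, a hexasubstituted fluoroarene carrying the lavandulyl chain, the hydroxyisopentyl chain and an α-(methoxymethoxy)acetyl group, comes from 5-fluororesorcinol by three directed metalations and a Negishi coupling.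

Key step: step 13

Assumption: n-BuLi metalates 2 at the carbon flanked by the two OMOM groups (double chelation) and not next to fluorine.
Assumption: one of the two pseudoenantiomeric cinchona salts is taken to deliver the (2R,3R) series in step 13; the choice between them is made by trial.

Step 1
Reactants: 1 5-fluorobenzene-1,3-diol
Product: 2 1-fluoro-3,5-bis(methoxymethoxy)benzene
Conditions: NaH, MOMCl, DMF, 0 °C → rt
Reagents that add atoms: chloromethyl methyl ether (MOMCl), COCCl
Why: Williamson-type O-alkylation of the bis-phenoxide gives the bis-MOM ether, which protects both phenols against base and supplies the directing groups for the later metalations.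

Step 2
Reactants: 2 1-fluoro-3,5-bis(methoxymethoxy)benzene; 3 1-bromo-3-methylbut-2-ene (prenyl bromide)
Product: 5 5-fluoro-1,3-bis(methoxymethoxy)-2-(3-methylbut-2-en-1-yl)benzene, via aryllithium 4 (not isolated)
Conditions: n-BuLi, THF, −40 °C; then CuBr·SMe2 (10 mol %), 3, −78 °C → rt
Reagents that add atoms: none
Why: Directed ortho-metalation occurs at the C–H flanked by the two chelating OMOM groups and the copper-catalysed SN2 allylation of aryllithium 4 with prenyl bromide then places the future C6 side chain between the two oxygens.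

Step 3
Reactants: 5 5-fluoro-1,3-bis(methoxymethoxy)-2-(3-methylbut-2-en-1-yl)benzene
Product: 6 4-[4-fluoro-2,6-bis(methoxymethoxy)phenyl]-2-methylbutan-2-ol
Conditions: Co(acac)2 (20 mol %), PhSiH3, O2 (1 atm), THF, rt
Reagents that add atoms: dioxygen, O=O
Why: Mukaiyama hydration (hydrogen-atom transfer from a cobalt hydride, capture of the tertiary radical by O2 and reduction of the peroxide by the silane) converts the only alkene present into the Markovnikov tertiary alcohol.

Step 4
Reactants: 6 4-[4-fluoro-2,6-bis(methoxymethoxy)phenyl]-2-methylbutan-2-ol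
Product: 8 4-[4-fluoro-3-iodo-2,6-bis(methoxymethoxy)phenyl]-2-methylbutan-2-ol, via dilithio species 7 (not isolated)
Conditions: n-BuLi (2.2 equiv), THF, −78 °C; then I2, −78 °C → rt; aq. Na2S2O3
Reagents that add atoms: iodine, [I][I]
Why: After the hydroxyl is deprotonated, directed ortho-metalation takes place at one of the two equivalent C–H positions flanked by fluorine and OMOM, and iodinolysis of aryllithium 7 at −78 °C, below the temperature at which LiF is lost, gives the aryl iodide.

Step 5
Reactants: 9 (S)-4-benzyloxazolidin-2-one; 10 3-methylbut-2-enoyl chloride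
Product: 12 (S)-4-benzyl-3-(3-methylbut-2-enoyl)oxazolidin-2-one, via lithium oxazolidinide 11 (not isolated)
Conditions: n-BuLi, THF, −78 °C; then 10, −78 → 0 °C
Reagents that add atoms: none
Why: N-acylation of the lithiated oxazolidinone with the acid chloride attaches the chiral auxiliary that controls the lavandulyl stereocentre.

Step 6
Reactants: 12 (S)-4-benzyl-3-(3-methylbut-2-enoyl)oxazolidin-2-one; 3 1-bromo-3-methylbut-2-ene
Product: 14 (S)-4-benzyl-3-[(2S)-5-methyl-2-(prop-1-en-2-yl)hex-4-enoyl]oxazolidin-2-one, via sodium dienolate 13 (not isolated)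
Conditions: NaN(SiMe3)2, THF, −78 °C; then 3, −78 → −40 °C
Reagents that add atoms: none
Why: In this auxiliary-controlled deconjugative enolate alkylation the chelated Z-dienolate 13 reacts with prenyl bromide at its α-carbon on the face opposite to the benzyl group, which creates the lavandulyl stereocentre in the (S) configuration and moves the double bond into the isopropenyl position.

Step 7
Reactants: 14 (S)-4-benzyl-3-[(2S)-5-methyl-2-(prop-1-en-2-yl)hex-4-enoyl]oxazolidin-2-one
Product: 15 (2S)-5-methyl-2-(prop-1-en-2-yl)hex-4-en-1-ol [(S)-lavandulol]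
Conditions: LiBH4, H2O (1 equiv), Et2O, 0 °C
Reagents that add atoms: none
Why: Hydride reduction of the exocyclic imide carbonyl (reductive auxiliary cleavage) releases the primary alcohol without touching the α-stereocentre and returns the oxazolidinone.

Step 8
Reactants: 15 (2S)-5-methyl-2-(prop-1-en-2-yl)hex-4-en-1-ol
Product: 16 (3S)-3-(iodomethyl)-2,6-dimethylhepta-1,5-diene [(S)-lavandulyl iodide]
Conditions: I2, PPh3, imidazole, CH2Cl2, 0 °C → rt
Reagents that add atoms: iodine, [I][I]
Why: The Appel reaction replaces the primary hydroxyl by iodide through SN2 displacement of an oxyphosphonium leaving group, one carbon away from the stereocentre, which is therefore retained.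

Step 9
Reactants: 16 (3S)-3-(iodomethyl)-2,6-dimethylhepta-1,5-diene; 8 4-[4-fluoro-3-iodo-2,6-bis(methoxymethoxy)phenyl]-2-methylbutan-2-ol
Product: 18 4-{4-fluoro-2,6-bis(methoxymethoxy)-3-[(2R)-5-methyl-2-(prop-1-en-2-yl)hex-4-en-1-yl]phenyl}-2-methylbutan-2-ol, via alkylzinc iodide 17 (not isolated)
Conditions: 16, Zn (Me3SiCl-activated), LiCl, THF, 40 °C; then 8, Pd(OAc)2 (3 mol %), SPhos (6 mol %), THF, rt → 50 °C
Reagents that add atoms: none
Why: Negishi sp3–sp2 coupling: zinc inserts into the primary C–I bond, the stereocentre β to zinc is not involved, and the bulky biarylphosphine makes reductive elimination from the aryl(alkyl)palladium intermediate faster than β-hydride elimination, so the lavandulyl group is attached with unchanged geometry (its descriptor becomes R only because the CIP priorities change).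

Step 10
Reactants: 19 methyl 2-hydroxyacetate (methyl glycolate)
Product: 20 methyl 2-(methoxymethoxy)acetate
Conditions: MOMCl, i-Pr2NEt, CH2Cl2, 0 °C → rt
Reagents that add atoms: chloromethyl methyl ether (MOMCl), COCCl
Why: O-alkylation of the primary hydroxyl with MOMCl under amine base gives the acetal without attacking the ester.

Step 11
Reactants: 20 methyl 2-(methoxymethoxy)acetate
Product: 21 N-methoxy-2-(methoxymethoxy)-N-methylacetamide
Conditions: MeNH(OMe)·HCl, i-PrMgCl, THF, −20 → 0 °C
Reagents that add atoms: N,O-dimethylhydroxylamine hydrochloride, CNOC.Cl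
Why: Aminolysis of the ester by the chloromagnesium amide of N,O-dimethylhydroxylamine (Weinreb amide synthesis) gives the acylating agent for the ketone synthesis.

Step 12
Reactants: 18 4-{4-fluoro-2,6-bis(methoxymethoxy)-3-[(2R)-5-methyl-2-(prop-1-en-2-yl)hex-4-en-1-yl]phenyl}-2-methylbutan-2-ol; 21 N-methoxy-2-(methoxymethoxy)-N-methylacetamide
Product: 23 1-{2-fluoro-5-(3-hydroxy-3-methylbutyl)-4,6-bis(methoxymethoxy)-3-[(2R)-5-methyl-2-(prop-1-en-2-yl)hex-4-en-1-yl]phenyl}-2-(methoxymethoxy)ethan-1-one, via dilithio species 22 (not isolated)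
Conditions: n-BuLi (2.2 equiv), THF, −78 °C; then 21, −78 → −40 °C; aq. NH4Cl
Reagents that add atoms: none
Why: Directed ortho-metalation at the last aromatic C–H (between fluorine and OMOM) and Weinreb ketone synthesis, in which the chelated tetrahedral adduct of aryllithium 22 collapses only on work-up, give the α-(methoxymethoxy) ketone without over-addition.

Step 13
Reactants: 23 1-{2-fluoro-5-(3-hydroxy-3-methylbutyl)-4,6-bis(methoxymethoxy)-3-[(2R)-5-methyl-2-(prop-1-en-2-yl)hex-4-en-1-yl]phenyl}-2-(methoxymethoxy)ethan-1-one; 24 2,4-bis(methoxymethoxy)benzaldehyde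
Product: 26 (2R,3R)-2-[2,4-bis(methoxymethoxy)phenyl]-6-(3-hydroxy-3-methylbutyl)-3,5,7-tris(methoxymethoxy)-8-[(2R)-5-methyl-2-(prop-1-en-2-yl)hex-4-en-1-yl]-2,3-dihydro-4H-chromen-4-one, via anti-aldolate 25 (not isolated)
Conditions: 23, 24, O-allyl-N-(9-anthracenylmethyl)cinchonidinium or -cinchoninium bromide (20 mol %, the pseudoenantiomer that gives 2R,3R), CsOH·H2O, toluene/CH2Cl2, −40 °C → rt
Reagents that add atoms: none
Why: Proposed new method: under solid–liquid phase transfer the chiral ammonium enolate of 23 adds reversibly to aldehyde 24 (C2–C3), and the ion-paired alkoxide O1 of aldolate 25 then displaces fluoride at C8a, which the ortho C4 carbonyl activates through a Meisenheimer intermediate (O1–C8a), so that both bonds form in one operation. The closest known reaction types are the cinchona-ammonium phase-transfer aldol and alkylation of α-alkoxy aryl ketones (glycolate equivalents), the base-mediated domino aldol/SNAr annulation of 2-fluoroaryl carbonyl compounds and cation-directed enantioselective SNAr. Ring C closes by a six-membered addition–elimination that is 6-endo-trig with respect to the C4a=C8a bond conjugated to C4=O (6-exo-trig with respect to C8a=C8). C2 should be set in a Curtin–Hammett selection among the retro-aldol-equilibrating aldolates by the chiral cation bound to O1 in the ring-closing transition state, and C3 follows as 2,3-trans because aryl and OMOM are both equatorial in that transition state and the C3–H of any cis product can epimerise under the basic conditions. The step needs attack by O1 alone at a single C–F site: the MOM cap on the C3 oxygen excludes group migration and five-ring (benzofuranone) closure, the tertiary hydroxyl is para to C8a and cannot reach it, and C8a carries the only fluorine. The remote lavandulyl centre exerts no control, so the diastereomer purity of 26 should mirror the selectivity of the catalyst.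

Step 14
Reactants: 26 (2R,3R)-2-[2,4-bis(methoxymethoxy)phenyl]-6-(3-hydroxy-3-methylbutyl)-3,5,7-tris(methoxymethoxy)-8-[(2R)-5-methyl-2-(prop-1-en-2-yl)hex-4-en-1-yl]-2,3-dihydro-4H-chromen-4-one
Product: 27 (2R,3R)-2-(2,4-dihydroxyphenyl)-3,5,7-trihydroxy-6-(3-hydroxy-3-methylbutyl)-8-[(2R)-5-methyl-2-(prop-1-en-2-yl)hex-4-en-1-yl]-2,3-dihydro-4H-chromen-4-one (CNP0183552.3)
Conditions: 3 M aq. HCl, MeOH, 40 °C
Reagents that add atoms: none
Why: Acid-catalysed acetal methanolysis removes the four aryl MOM groups and the C3 MOM group in one operation, while the temperature is kept low so that the tertiary alcohol, the two alkenes and the C2 and C3 stereocentres are left untouched.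

Compound list

1 | 5-fluorobenzene-1,3-diol | Oc1cc(O)cc(F)c1 | starting material
2 | 1-fluoro-3,5-bis(methoxymethoxy)benzene | COCOc1cc(F)cc(OCOC)c1 | intermediate
3 | 1-bromo-3-methylbut-2-ene (prenyl bromide) | CC(C)=CCBr | starting material
4 | [4-fluoro-2,6-bis(methoxymethoxy)phenyl]lithium | [Li]c1c(OCOC)cc(F)cc1OCOC | intermediate
5 | 5-fluoro-1,3-bis(methoxymethoxy)-2-(3-methylbut-2-en-1-yl)benzene | COCOc1cc(F)cc(OCOC)c1CC=C(C)C | intermediate
6 | 4-[4-fluoro-2,6-bis(methoxymethoxy)phenyl]-2-methylbutan-2-ol | COCOc1cc(F)cc(OCOC)c1CCC(C)(C)O | intermediate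
7 | lithium 4-[4-fluoro-3-lithio-2,6-bis(methoxymethoxy)phenyl]-2-methylbutan-2-olate | [Li]OC(C)(C)CCc1c(OCOC)cc(F)c([Li])c1OCOC | intermediate
8 | 4-[4-fluoro-3-iodo-2,6-bis(methoxymethoxy)phenyl]-2-methylbutan-2-ol | CC(C)(O)CCc1c(OCOC)cc(F)c(I)c1OCOC | intermediate
9 | (S)-4-benzyloxazolidin-2-one | O=C1N[C@@H](Cc2ccccc2)CO1 | starting material
10 | 3-methylbut-2-enoyl chloride | CC(C)=CC(=O)Cl | starting material
11 | N-lithio-(S)-4-benzyloxazolidin-2-one | [Li]N1[C@@H](Cc2ccccc2)COC1=O | intermediate
12 | (S)-4-benzyl-3-(3-methylbut-2-enoyl)oxazolidin-2-one | CC(C)=CC(=O)N1[C@@H](Cc2ccccc2)COC1=O | intermediate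
13 | sodium (1Z)-1-[(4S)-4-benzyl-2-oxooxazolidin-3-yl]-3-methylbuta-1,3-dien-1-olate | C=C(C)/C=C(\O[Na])N1[C@@H](Cc2ccccc2)COC1=O | intermediate
14 | (S)-4-benzyl-3-[(2S)-5-methyl-2-(prop-1-en-2-yl)hex-4-enoyl]oxazolidin-2-one | C=C(C)[C@H](CC=C(C)C)C(=O)N1[C@@H](Cc2ccccc2)COC1=O | intermediate
15 | (2S)-5-methyl-2-(prop-1-en-2-yl)hex-4-en-1-ol, (S)-lavandulol | C=C(C)[C@H](CC=C(C)C)CO | intermediate
16 | (3S)-3-(iodomethyl)-2,6-dimethylhepta-1,5-diene, (S)-lavandulyl iodide | C=C(C)[C@H](CC=C(C)C)CI | intermediate
17 | [(2S)-5-methyl-2-(prop-1-en-2-yl)hex-4-en-1-yl]zinc iodide | C=C(C)[C@H](CC=C(C)C)C[Zn]I | intermediate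
18 | 4-{4-fluoro-2,6-bis(methoxymethoxy)-3-[(2R)-5-methyl-2-(prop-1-en-2-yl)hex-4-en-1-yl]phenyl}-2-methylbutan-2-ol | C=C(C)[C@H](CC=C(C)C)Cc1c(F)cc(OCOC)c(CCC(C)(C)O)c1OCOC | intermediate
19 | methyl 2-hydroxyacetate (methyl glycolate) | COC(=O)CO | starting material
20 | methyl 2-(methoxymethoxy)acetate | COCOCC(=O)OC | intermediate
21 | N-methoxy-2-(methoxymethoxy)-N-methylacetamide | COCOCC(=O)N(C)OC | intermediate
22 | lithium 4-{4-fluoro-5-lithio-2,6-bis(methoxymethoxy)-3-[(2R)-5-methyl-2-(prop-1-en-2-yl)hex-4-en-1-yl]phenyl}-2-methylbutan-2-olate | C=C(C)[C@H](CC=C(C)C)Cc1c(F)c([Li])c(OCOC)c(CCC(C)(C)O[Li])c1OCOC | intermediate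
23 | 1-{2-fluoro-5-(3-hydroxy-3-methylbutyl)-4,6-bis(methoxymethoxy)-3-[(2R)-5-methyl-2-(prop-1-en-2-yl)hex-4-en-1-yl]phenyl}-2-(methoxymethoxy)ethan-1-one | C=C(C)[C@H](CC=C(C)C)Cc1c(F)c(C(=O)COCOC)c(OCOC)c(CCC(C)(C)O)c1OCOC | intermediate
24 | 2,4-bis(methoxymethoxy)benzaldehyde | COCOc1ccc(C=O)c(OCOC)c1 | starting material
25 | anti-aldolate: (1R,2R)-1-[2,4-bis(methoxymethoxy)phenyl]-3-{aryl of 23}-2-(methoxymethoxy)-3-oxopropan-1-olate, ion-paired with the catalyst cation in the flask and drawn as the caesium salt | C=C(C)[C@H](CC=C(C)C)Cc1c(F)c(C(=O)[C@H](OCOC)[C@H]([O-])c2ccc(OCOC)cc2OCOC)c(OCOC)c(CCC(C)(C)O)c1OCOC.[Cs+] | intermediate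
26 | (2R,3R)-2-[2,4-bis(methoxymethoxy)phenyl]-6-(3-hydroxy-3-methylbutyl)-3,5,7-tris(methoxymethoxy)-8-[(2R)-5-methyl-2-(prop-1-en-2-yl)hex-4-en-1-yl]-2,3-dihydro-4H-chromen-4-one | C=C(C)[C@H](CC=C(C)C)Cc1c(OCOC)c(CCC(C)(C)O)c(OCOC)c2c1O[C@H](c1ccc(OCOC)cc1OCOC)[C@@H](OCOC)C2=O | intermediate
27 | (2R,3R)-2-(2,4-dihydroxyphenyl)-3,5,7-trihydroxy-6-(3-hydroxy-3-methylbutyl)-8-[(2R)-5-methyl-2-(prop-1-en-2-yl)hex-4-en-1-yl]-2,3-dihydro-4H-chromen-4-one | C=C(C)[C@H](CC=C(C)C)Cc1c(O)c(CCC(C)(C)O)c(O)c2c1O[C@H](c1ccc(O)cc1O)[C@@H](O)C2=O | target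

Total step count: 14.
Longest linear sequence: 8 steps (steps 1, 2, 3, 4, 9, 12, 13, 14; the lavandulyl branch through steps 5–8 is equally long).

Steps most likely to fail

Step 13 (proposed new method). The ring closure onto the electron-rich ring A may be slower than unselective background cyclisation at the inorganic base, so that facial control by the chiral cation is poor. Retro-aldol cleavage or elimination may also outrun the fluoride displacement. The fallback uses known chemistry, sets out from 23 and 24 and returns at 26. Ketone 23 is enolised with LiN(SiMe3)2 in THF at −78 °C and aldehyde 24 is added. The mixture is then warmed in THF/DMPU until the alkoxide SNAr is complete. This substrate-independent aldol/SNAr sequence should give both 2,3-trans products, 26 and its (2S,3S)-diastereomer F1, which are separated by preparative HPLC on a chiral stationary phase. Only 26 is carried on.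

Step 9. β-Hydride elimination at the aryl(alkyl)palladium stage, where the β-hydrogen is allylic, may give reduced arene and diene and may erode the lavandulyl stereocentre. Zinc insertion may also be sluggish. The fallback sets out from 15 and 6 and returns at 18. Alcohol 15 is converted into (S)-lavandulyl triflate F2 (Tf2O, 2,6-lutidine, CH2Cl2, −78 °C). F2 is added at −78 °C to dilithio species 7, generated from 6 as in step 4. Direct SN2 alkylation of the aryllithium should give 18 without palladium and without iodide 8.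

Step 14. Acid may induce cyclisation of the tertiary alcohol or of the lavandulyl alkenes onto the liberated 5- and 7-hydroxyls (chroman formation), or the C3 acetal may cleave incompletely. The fallback sets out from 26 and returns at 27. Non-acidic transprotection with Et3SiOTf and 2,2′-bipyridyl (CH2Cl2, 0 °C; then H2O) should convert the aryl MOM ethers into triethylsilyl ethers, silylate the tertiary hydroxyl and free the C3 hydroxyl on aqueous work-up. This gives the pentakis(triethylsilyl) ether F3. Et3N·3HF in THF then removes all silyl groups under essentially neutral conditions.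

Further compounds

F1 | step 13 | (2S,3S)-2-[2,4-bis(methoxymethoxy)phenyl]-6-(3-hydroxy-3-methylbutyl)-3,5,7-tris(methoxymethoxy)-8-[(2R)-5-methyl-2-(prop-1-en-2-yl)hex-4-en-1-yl]-2,3-dihydro-4H-chromen-4-one | C=C(C)[C@H](CC=C(C)C)Cc1c(OCOC)c(CCC(C)(C)O)c(OCOC)c2c1O[C@@H](c1ccc(OCOC)cc1OCOC)[C@H](OCOC)C2=O
F2 | step 9 | (2S)-5-methyl-2-(prop-1-en-2-yl)hex-4-en-1-yl trifluoromethanesulfonate | C=C(C)[C@H](CC=C(C)C)COS(=O)(=O)C(F)(F)F
F3 | step 14 | (2R,3R)-3-hydroxy-2-[2,4-bis(triethylsilyloxy)phenyl]-5,7-bis(triethylsilyloxy)-6-[3-methyl-3-(triethylsilyloxy)butyl]-8-[(2R)-5-methyl-2-(prop-1-en-2-yl)hex-4-en-1-yl]-2,3-dihydro-4H-chromen-4-one | C=C(C)[C@H](CC=C(C)C)Cc1c(O[Si](CC)(CC)CC)c(CCC(C)(C)O[Si](CC)(CC)CC)c(O[Si](CC)(CC)CC)c2c1O[C@H](c1ccc(O[Si](CC)(CC)CC)cc1O[Si](CC)(CC)CC)[C@@H](O)C2=O
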